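**Plan**
1. The target is read as epicatechin-(4β→8)-epicatechin-(4β→6)-epicatechin. After removal of benzyl and bromine groups, the retrosynthesis cuts in one operation the C4–C4a bond of the middle pyran ring and the C4(middle)–C6(bottom) interflavan bond. It then cuts the O1–C2 aryl ether bond (phenoxide plus cis-epoxide) and last the C4(top)–C8(middle) bond (top cation plus a bromophenol).
2. Enabling feature: C4 of the middle unit is a methine benzylic to two phloroglucinol-type rings, namely C4a of its own ring A (ortho to the ring oxygen O1 on C8a) and C6 of the bottom ring A (between O5 and O7). It is therefore a latent aldehyde carbon that two arenes can attack in turn, the first through the six-membered tether O1–C2–C3–C4.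
3. Forward: (−)-epicatechin gives, with its rings intact, the C8-brominated bottom nucleophile and the C4-activated top electrophile. The top unit is joined to a para-brominated phloroglucinol phenol (the future ring A of the middle unit), and this phenol opens a cis-epoxy acetal.
4. An acid cascade then closes the middle pyran ring (O1, C2, C3, C4, C4a, C8a), the only ring made in the route and the last to close, and joins the bottom unit in the same flask; hydrogenolysis finishes.
5. Stereochemistry: C2/C3 of top and bottom come from the chiral pool. Middle C2/C3 come from catalyst-controlled epoxidation of a Z-alkene followed by SN2 inversion at C2 (2,3-cis). Both C4 centres come from attack on cyclic benzylic cations anti to the axial 3-OH.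

Key step: step 10

Assumption: each flavan unit is 2R,3R and each interflavan bond is trans to the neighbouring 3-OH (4β), as the SMILES gives; the phenol, aryl bromide and alkynyl acetal building blocks are taken as purchasable.

Step 1
Reactants: 1 (−)-epicatechin
Product: 2 5,7,3',4'-tetra-O-benzylepicatechin
Conditions: BnBr (4.4 equiv), K2CO3, DMF, 0 °C to rt
Reagents that add atoms: benzyl bromide, BrCc1ccccc1
Why: Williamson ether synthesis in which carbonate deprotonates only the four phenols, so the C3 alcohol and both stereocentres should remain untouched.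

Step 2
Reactants: 2 5,7,3',4'-tetra-O-benzylepicatechin
Product: 3 8-bromo-5,7,3',4'-tetra-O-benzylepicatechin
Conditions: NBS (1.0 equiv), CH2Cl2, −40 °C
Reagents that add atoms: N-bromosuccinimide, O=C1CCC(=O)N1Br
Why: Electrophilic aromatic bromination at C8, the more nucleophilic of the two free ring A carbons of a 5,7-dialkoxyflavan, which blocks C8 in what become the bottom and the top unit.

Step 3
Reactants: 3 8-bromo-5,7,3',4'-tetra-O-benzylepicatechin
Product: 4 8-bromo-4β-(2-ethoxyethoxy)-5,7,3',4'-tetra-O-benzylepicatechin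
Conditions: DDQ (2 equiv), 2-ethoxyethanol (5 equiv), CH2Cl2, rt
Reagents that add atoms: 2-ethoxyethanol, CCOCCO
Why: Benzylic oxidation by hydride abstraction with DDQ, in which the C4 cation stabilised by O1, O5 and O7 is trapped by the alcohol trans to the C3 hydroxyl; the C4 configuration is of no consequence because this ether is ionised again in step 5.

Step 4
Reactants: 5 3,5-bis(benzyloxy)phenol
Product: 6 4-bromo-3,5-bis(benzyloxy)phenol
Conditions: NBS (1.0 equiv), MeCN, −20 °C
Reagents that add atoms: N-bromosuccinimide, O=C1CCC(=O)N1Br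
Why: Electrophilic aromatic bromination of a phenol in a polar solvent, which should favour the carbon para to the hydroxyl; the bromine leaves only the two equivalent ortho carbons free, later blocks C6 of the middle unit, and is removed in step 11.

Step 5
Reactants: 4 8-bromo-4β-(2-ethoxyethoxy)-5,7,3',4'-tetra-O-benzylepicatechin; 6 4-bromo-3,5-bis(benzyloxy)phenol
Product: 7 2-[8-bromo-5,7,3',4'-tetra-O-benzylepicatechin-4β-yl]-4-bromo-3,5-bis(benzyloxy)phenol
Conditions: 6 (3 equiv), Me3SiOTf (0.2 equiv), CH2Cl2, −78 to −30 °C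
Reagents that add atoms: none
Why: Lewis-acid-promoted Friedel–Crafts coupling of a 4-alkoxyflavan-3-ol with a phloroglucinol-type nucleophile, in which the phenol attacks the C4 cation through one of its two equivalent free ortho carbons and the new C4 stereocentre is set trans to the axial C3 hydroxyl (4β) by approach anti to that group on the half-chair cation.

Step 6
Reactants: 8 4-bromo-1,2-bis(benzyloxy)benzene; 9 3,3-diethoxyprop-1-yne
Product: 10 4-(3,3-diethoxyprop-1-yn-1-yl)-1,2-bis(benzyloxy)benzene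
Conditions: Pd(PPh3)2Cl2 (3 mol %), CuI (5 mol %), Et3N, 70 °C
Reagents that add atoms: none
Why: Sonogashira coupling of an aryl bromide with a terminal alkyne, to which the acetal and the benzyl ethers are inert.

Step 7
Reactants: 10 4-(3,3-diethoxyprop-1-yn-1-yl)-1,2-bis(benzyloxy)benzene
Product: 11 (Z)-4-(3,3-diethoxyprop-1-en-1-yl)-1,2-bis(benzyloxy)benzene
Conditions: H2 (1 atm), Pd on CaCO3 poisoned with Pb(OAc)2, quinoline, EtOAc, rt
Reagents that add atoms: none
Why: Lindlar semihydrogenation, in which syn delivery of hydrogen on the poisoned surface should give the Z-alkene and leave benzyl ethers and acetal intact.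

Step 8
Reactants: 11 (Z)-4-(3,3-diethoxyprop-1-en-1-yl)-1,2-bis(benzyloxy)benzene
Product: 12 (2S,3S)-2-[3,4-bis(benzyloxy)phenyl]-3-(diethoxymethyl)oxirane (cis)
Conditions: (S,S)-N,N'-bis(3,5-di-tert-butylsalicylidene)-1,2-cyclohexanediaminomanganese chloride (C36H52ClMnN2O2, 5 mol %), 4-phenylpyridine N-oxide (20 mol %), aq NaOCl (pH 11.3), CH2Cl2, 0 °C
Reagents that add atoms: sodium hypochlorite, [Na+].[O-]Cl
Why: Jacobsen–Katsuki epoxidation of a cis-disubstituted aryl alkene, the substrate class it serves best, in which the (S,S)-catalyst should deliver oxygen to the enantioface that makes the benzylic carbon S (by analogy with (Z)-cinnamate esters and indene) and so sets C2 and C3 of the middle unit.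

Step 9
Reactants: 7 2-[8-bromo-5,7,3',4'-tetra-O-benzylepicatechin-4β-yl]-4-bromo-3,5-bis(benzyloxy)phenol; 12 (2S,3S)-2-[3,4-bis(benzyloxy)phenyl]-3-(diethoxymethyl)oxirane
Product: 13 (2S,3R)-3-[3,4-bis(benzyloxy)phenyl]-3-{2-[8-bromo-5,7,3',4'-tetra-O-benzylepicatechin-4β-yl]-4-bromo-3,5-bis(benzyloxy)phenoxy}-1,1-diethoxypropan-2-ol
Conditions: 12 (1.3 equiv), Cs2CO3 (0.5 equiv), DMF, 80 °C
Reagents that add atoms: none
Why: Base-mediated SN2 opening of an aryl epoxide by a phenoxide at the benzylic carbon (activated by the electron-rich aryl group, whereas the other carbon is shielded and deactivated by the acetal), whose inversion turns the cis-epoxide into the ether alcohol with the 2,3-cis relationship of the future ring.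

Step 10
Reactants: 13 the aryl ether acetal of step 9; 3 8-bromo-5,7,3',4'-tetra-O-benzylepicatechin
Product: 15 8-bromo-tetra-O-benzylepicatechin-(4β→8)-6-bromo-tetra-O-benzylepicatechin-(4β→6)-8-bromo-tetra-O-benzylepicatechin, via 4-ethoxyflavan dimer 14 (not isolated)
Conditions: 3 (3 equiv), Me3SiOTf (0.5 equiv), CH2Cl2, −78 to −30 °C, slow addition of 13; then Et3N
Reagents that add atoms: none
Why: Proposed new method: Me3SiOTf ionises the diethyl acetal of 13 to an oxocarbenium ion at C4, the only free carbon of the tethered aryl ether ring (C4a, ortho to O1) attacks it to give the 4-ethoxyflavan-3-ol 14, and 14 loses ethanol to the C4 cation stabilised by O1, O5 and O7, which C6 of 3 captures. The closest known reaction types are the acid-mediated cyclisation of 3-aryloxypropanal acetals to 4-alkoxychromans and the Lewis-acid coupling of 4-alkoxyflavan-3-ols with flavan-3-ol nucleophiles, here run in one flask on an acyclic 2-hydroxy-3-aryloxy acetal. The pyran ring closes by a 6-exo-trig Friedel–Crafts attack of an arene carbon on the oxocarbenium carbon, with the C4a–C8a bond of ring A inside the new ring. C2 and C3 come unchanged from 13, and the new C4 stereocentre should be set by the ring itself: in the half-chair cation the C2 aryl group is equatorial and the C3 hydroxyl axial, so 3 adds to the opposite face, trans to the 3-OH (4β). The step needs site selectivity in both arenes and a stop after one intermolecular arylation: the ether tether, the para bromine and the top unit on the second ortho carbon leave C4a as the only carbon that can close a six-membered ring, the C8 bromine of 3 leaves C6 as its only free ring A carbon, and because every ring A of 13, 14 and 15 is substituted at C8 the excess of 3 should outcompete chain growth. Should 3 intercept the acyclic oxocarbenium ion before ring closure, the resulting benzylic ether ionises again and closes onto the same C4a, so both orders converge on 15.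

Step 11
Reactants: 15 the tribromo dodeca-O-benzyl trimer of step 10
Product: 16 epicatechin-(4β→8)-epicatechin-(4β→6)-epicatechin (CNP0178679.3)
Conditions: H2 (1 atm), Pd(OH)2/C, Et3N (3.5 equiv), THF/MeOH/H2O, rt
Reagents that add atoms: none
Why: Hydrogenolysis that cleaves the twelve benzyl ethers to toluene and reduces the three aryl C–Br bonds, with Et3N taking up HBr so that the acid-labile interflavan bonds survive and no stereocentre is touched.

**Compound list**
1 | (−)-epicatechin, (2R,3R)-2-(3,4-dihydroxyphenyl)chroman-3,5,7-triol | Oc1cc(O)c2c(c1)O[C@H](c1ccc(O)c(O)c1)[C@H](O)C2 | starting material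
2 | 5,7,3',4'-tetra-O-benzylepicatechin, (2R,3R)-5,7-bis(benzyloxy)-2-[3,4-bis(benzyloxy)phenyl]chroman-3-ol | C(c1ccccc1)Oc1cc(OCc3ccccc3)c2c(c1)O[C@H](c1ccc(OCc3ccccc3)c(OCc3ccccc3)c1)[C@H](O)C2 | intermediate
3 | 8-bromo-5,7,3',4'-tetra-O-benzylepicatechin (2R,3R) | C(c1ccccc1)Oc1cc(OCc3ccccc3)c2c(c1Br)O[C@H](c1ccc(OCc3ccccc3)c(OCc3ccccc3)c1)[C@H](O)C2 | intermediate
4 | 8-bromo-4β-(2-ethoxyethoxy)-5,7,3',4'-tetra-O-benzylepicatechin (2R,3R,4S; ether trans to 3-OH) | C(c1ccccc1)Oc1cc(OCc3ccccc3)c2c(c1Br)O[C@H](c1ccc(OCc3ccccc3)c(OCc3ccccc3)c1)[C@H](O)[C@H]2OCCOCC | intermediate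
5 | 3,5-bis(benzyloxy)phenol | Oc1cc(OCc2ccccc2)cc(OCc2ccccc2)c1 | starting material
6 | 4-bromo-3,5-bis(benzyloxy)phenol | Oc1cc(OCc2ccccc2)c(Br)c(OCc2ccccc2)c1 | intermediate
7 | 2-[8-bromo-5,7,3',4'-tetra-O-benzylepicatechin-4β-yl]-4-bromo-3,5-bis(benzyloxy)phenol (aryl group trans to the 3-OH) | C(c1ccccc1)Oc1cc(OCc3ccccc3)c2c(c1Br)O[C@H](c1ccc(OCc3ccccc3)c(OCc3ccccc3)c1)[C@H](O)[C@H]2c1c(OCc3ccccc3)c(Br)c(OCc3ccccc3)cc1O | intermediate
8 | 4-bromo-1,2-bis(benzyloxy)benzene | Brc1ccc(OCc2ccccc2)c(OCc2ccccc2)c1 | starting material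
9 | 3,3-diethoxyprop-1-yne | C#CC(OCC)OCC | starting material
10 | 4-(3,3-diethoxyprop-1-yn-1-yl)-1,2-bis(benzyloxy)benzene | CCOC(OCC)C#Cc1ccc(OCc2ccccc2)c(OCc2ccccc2)c1 | intermediate
11 | (Z)-4-(3,3-diethoxyprop-1-en-1-yl)-1,2-bis(benzyloxy)benzene | CCOC(OCC)/C=C\c1ccc(OCc2ccccc2)c(OCc2ccccc2)c1 | intermediate
12 | (2S,3S)-2-[3,4-bis(benzyloxy)phenyl]-3-(diethoxymethyl)oxirane (cis) | CCOC(OCC)[C@H]1O[C@H]1c1ccc(OCc2ccccc2)c(OCc2ccccc2)c1 | intermediate
13 | (2S,3R)-3-[3,4-bis(benzyloxy)phenyl]-3-{2-[8-bromo-5,7,3',4'-tetra-O-benzylepicatechin-4β-yl]-4-bromo-3,5-bis(benzyloxy)phenoxy}-1,1-diethoxypropan-2-ol | C(c1ccccc1)Oc1cc(OCc3ccccc3)c2c(c1Br)O[C@H](c1ccc(OCc3ccccc3)c(OCc3ccccc3)c1)[C@H](O)[C@H]2c1c(OCc3ccccc3)c(Br)c(OCc3ccccc3)cc1O[C@H](c1ccc(OCc3ccccc3)c(OCc3ccccc3)c1)[C@H](O)C(OCC)OCC | intermediate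
14 | 8-bromo-5,7,3',4'-tetra-O-benzylepicatechin-(4β→8)-6-bromo-4-ethoxy-5,7,3',4'-tetra-O-benzylepicatechin (middle pyran ring closed, 2,3-cis; ethoxy-bearing C4 as a mixture of epimers) | C(c1ccccc1)Oc1cc(OCc3ccccc3)c2c(c1Br)O[C@H](c1ccc(OCc3ccccc3)c(OCc3ccccc3)c1)[C@H](O)[C@H]2c1c(OCc3ccccc3)c(Br)c(OCc3ccccc3)c2c1O[C@H](c1ccc(OCc3ccccc3)c(OCc3ccccc3)c1)[C@H](O)C2OCC | intermediate
15 | 8-bromo-5,7,3',4'-tetra-O-benzylepicatechin-(4β→8)-6-bromo-5,7,3',4'-tetra-O-benzylepicatechin-(4β→6)-8-bromo-5,7,3',4'-tetra-O-benzylepicatechin | C(c1ccccc1)Oc1cc(OCc3ccccc3)c2c(c1Br)O[C@H](c1ccc(OCc3ccccc3)c(OCc3ccccc3)c1)[C@H](O)[C@H]2c1c(OCc3ccccc3)c(Br)c(OCc3ccccc3)c2c1O[C@H](c1ccc(OCc3ccccc3)c(OCc3ccccc3)c1)[C@H](O)[C@H]2c1c(OCc3ccccc3)c(Br)c2c(c1OCc3ccccc3)C[C@@H](O)[C@@H](c1ccc(OCc3ccccc3)c(OCc3ccccc3)c1)O2 | intermediate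
16 | epicatechin-(4β→8)-epicatechin-(4β→6)-epicatechin (CNP0178679.3) | Oc1cc(O)c2c(c1)O[C@H](c1ccc(O)c(O)c1)[C@H](O)[C@H]2c1c(O)cc(O)c2c1O[C@H](c1ccc(O)c(O)c1)[C@H](O)[C@H]2c1c(O)cc2c(c1O)C[C@@H](O)[C@@H](c1ccc(O)c(O)c1)O2 | target

**Totals**
Total step count: 11. Longest linear sequence: 7 steps (steps 1, 2, 3, 5, 9, 10, 11).

**Steps most likely to fail**

Step 10 (key step). The oxocarbenium ion from 13 may fail to cyclise onto the bromine-deactivated, crowded aryl ether ring. It could instead be hydrolysed, be captured by 3 without ring closure, or the acid-labile benzylic aryl ether at C2 could ionise. The fallback uses known chemistry and takes the middle pyran ring from the chiral pool instead of closing it. It sets out from 2. DDQ and 2-ethoxyethanol give 4β-(2-ethoxyethoxy)-5,7,3',4'-tetra-O-benzylepicatechin F1. Me3SiOTf-promoted Friedel–Crafts coupling of F1 with an excess of 3 (C8 blocked, so C6 attacks) should give the dimer 5,7,3',4'-tetra-O-benzylepicatechin-(4β→6)-8-bromo-5,7,3',4'-tetra-O-benzylepicatechin F2. A second Me3SiOTf coupling of F2 with 4, at C8 of its upper unit, should give the dibromo dodeca-O-benzyl trimer F3. Hydrogenolysis of F3 under the conditions of step 11 comes back to the route at 16.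

Step 9. SN2 attack may be slow or unselective because the phenoxide oxygen of 7 sits next to the bulky flavan-4-yl group, so the epoxide may degrade or open at the wrong carbon. The fallback attaches the top unit last instead of first. It sets out from 12 and 6. The unhindered phenol 6 opens 12 under the same base catalysis to give (2S,3R)-3-[4-bromo-3,5-bis(benzyloxy)phenoxy]-3-[3,4-bis(benzyloxy)phenyl]-1,1-diethoxypropan-2-ol F4. The acid cascade of step 10, run on F4 with an excess of 3, should pass through 6-bromo-4-ethoxy-5,7,3',4'-tetra-O-benzylepicatechin F5 (not isolated) to the dimer 6-bromo-5,7,3',4'-tetra-O-benzylepicatechin-(4β→6)-8-bromo-5,7,3',4'-tetra-O-benzylepicatechin F6. Me3SiOTf coupling of F6 with 4 at C8 of the upper unit, its only free ring A carbon, comes back to the route at 15.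

Step 8. With the electron-rich aryl group, the stepwise oxygen transfer may leak to the trans-epoxide through bond rotation, or facial selectivity may be poor. The fallback replaces catalyst control by resolution against the enantiopure top unit. It sets out from 11. Dimethyldioxirane (acetone, 0 °C), a concerted and stereospecific oxygen donor, should give only the cis-epoxide as the racemate, that is 12 together with its enantiomer (2R,3R)-2-[3,4-bis(benzyloxy)phenyl]-3-(diethoxymethyl)oxirane F7. Opening of the racemate with 7 as in step 9 should give 13 and the diastereomeric ether alcohol with the (2R,3S)-configured side chain F8, which should separate on silica. The route is rejoined at 13.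

**Further compounds**
F1 | step 10 | 4β-(2-ethoxyethoxy)-5,7,3',4'-tetra-O-benzylepicatechin | C(c1ccccc1)Oc1cc(OCc3ccccc3)c2c(c1)O[C@H](c1ccc(OCc3ccccc3)c(OCc3ccccc3)c1)[C@H](O)[C@H]2OCCOCC
F2 | step 10 | 5,7,3',4'-tetra-O-benzylepicatechin-(4β→6)-8-bromo-5,7,3',4'-tetra-O-benzylepicatechin | c1c(OCc3ccccc3)cc(OCc3ccccc3)c2c1O[C@H](c1ccc(OCc3ccccc3)c(OCc3ccccc3)c1)[C@H](O)[C@H]2c1c(OCc3ccccc3)c(Br)c2c(c1OCc3ccccc3)C[C@@H](O)[C@@H](c1ccc(OCc3ccccc3)c(OCc3ccccc3)c1)O2
F3 | step 10 | 8-bromo-5,7,3',4'-tetra-O-benzylepicatechin-(4β→8)-5,7,3',4'-tetra-O-benzylepicatechin-(4β→6)-8-bromo-5,7,3',4'-tetra-O-benzylepicatechin | C(c1ccccc1)Oc1cc(OCc3ccccc3)c2c(c1Br)O[C@H](c1ccc(OCc3ccccc3)c(OCc3ccccc3)c1)[C@H](O)[C@H]2c1c(OCc3ccccc3)cc(OCc3ccccc3)c2c1O[C@H](c1ccc(OCc3ccccc3)c(OCc3ccccc3)c1)[C@H](O)[C@H]2c1c(OCc3ccccc3)c(Br)c2c(c1OCc3ccccc3)C[C@@H](O)[C@@H](c1ccc(OCc3ccccc3)c(OCc3ccccc3)c1)O2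
F4 | step 9 | (2S,3R)-3-[4-bromo-3,5-bis(benzyloxy)phenoxy]-3-[3,4-bis(benzyloxy)phenyl]-1,1-diethoxypropan-2-ol | CCOC(OCC)[C@@H](O)[C@H](Oc1cc(OCc2ccccc2)c(Br)c(OCc2ccccc2)c1)c1ccc(OCc2ccccc2)c(OCc2ccccc2)c1
F5 | step 9 | 6-bromo-4-ethoxy-5,7,3',4'-tetra-O-benzylepicatechin (C4 epimers, not isolated) | c1c(OCc3ccccc3)c(Br)c(OCc3ccccc3)c2c1O[C@H](c1ccc(OCc3ccccc3)c(OCc3ccccc3)c1)[C@H](O)C2OCC
F6 | step 9 | 6-bromo-5,7,3',4'-tetra-O-benzylepicatechin-(4β→6)-8-bromo-5,7,3',4'-tetra-O-benzylepicatechin | c1c(OCc3ccccc3)c(Br)c(OCc3ccccc3)c2c1O[C@H](c1ccc(OCc3ccccc3)c(OCc3ccccc3)c1)[C@H](O)[C@H]2c1c(OCc3ccccc3)c(Br)c2c(c1OCc3ccccc3)C[C@@H](O)[C@@H](c1ccc(OCc3ccccc3)c(OCc3ccccc3)c1)O2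
F7 | step 8 | (2R,3R)-2-[3,4-bis(benzyloxy)phenyl]-3-(diethoxymethyl)oxirane (cis, enantiomer of 12) | CCOC(OCC)[C@@H]1O[C@@H]1c1ccc(OCc2ccccc2)c(OCc2ccccc2)c1
F8 | step 8 | (2R,3S)-3-[3,4-bis(benzyloxy)phenyl]-3-{2-[8-bromo-5,7,3',4'-tetra-O-benzylepicatechin-4β-yl]-4-bromo-3,5-bis(benzyloxy)phenoxy}-1,1-diethoxypropan-2-ol (side-chain diastereomer of 13) | C(c1ccccc1)Oc1cc(OCc3ccccc3)c2c(c1Br)O[C@H](c1ccc(OCc3ccccc3)c(OCc3ccccc3)c1)[C@H](O)[C@H]2c1c(OCc3ccccc3)c(Br)c(OCc3ccccc3)cc1O[C@@H](c1ccc(OCc3ccccc3)c(OCc3ccccc3)c1)[C@@H](O)C(OCC)OCC
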